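1. Retrosynthesis: first cut the two C(sp)–thienyl bonds (twofold Sonogashira coupling, two equivalents of 5-bromo-2,2'-bithiophene). Then cut the ring bonds C1–C4 and C2–C3 of the cyclobutane (ketene–alkene [2+2]), and finally the two alkyne–alkene bonds of a (Z)-enediyne.
2. Enabling feature: in the four-membered ring, C3 and C4 are unsubstituted CH2 groups, and the adjacent stereocentres C1 and C2 each hold an alkynyl arm on the same face. The ring is therefore the sum of a C3–C4 two-carbon unit (dichloroketene as an ethylene surrogate) and the C1=C2 bond of a (Z)-hex-3-ene-1,5-diyne.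
3. Forward: (Z)-1,2-dichloroethylene is alkynylated twice. The cyclobutane, the only ring built, closes on the enediyne. CCl2 and C=O are taken down to CH2, and the bithienyl ends are attached last.
4. Stereochemistry: the cis relationship at C1/C2 is the Z geometry of the alkene, transferred by a suprafacial cycloaddition. The target is meso, so chiral intermediates are racemic and no absolute control is required.
5. The alkyne termini carry triisopropylsilyl caps while the ring is made and reduced. The caps shield the triple bonds from the ketene and keep the acylation-prone, light-sensitive bithiophenes out of the zinc/acid chloride and tin hydride steps.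

Key step: step 2

Step 1
Reactants: 1 (Z)-1,2-dichloroethylene; 2 ethynyltriisopropylsilane (2 equiv, one per C–Cl bond)
Product: 3 (Z)-1,6-bis(triisopropylsilyl)hex-3-ene-1,5-diyne
Conditions: 2 (2.3 equiv), Pd(PPh3)4 (cat.), CuI (cat.), n-BuNH2, benzene, rt
Reagents that add atoms: second equivalent of ethynyltriisopropylsilane 2, C#C[Si](C(C)C)(C(C)C)C(C)C
Why: A twofold Sonogashira coupling of the vinyl dichloride under n-butylamine-promoted Pd(PPh3)4/CuI catalysis consumes one molecule of 2 at each C–Cl bond and proceeds with retention, so the Z geometry of 1 is carried unchanged into enediyne 3.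

Step 2
Reactants: 3 (Z)-1,6-bis(triisopropylsilyl)hex-3-ene-1,5-diyne; 4 trichloroacetyl chloride
Product: 6 cis-2,2-dichloro-3,4-bis[(triisopropylsilyl)ethynyl]cyclobutan-1-one (racemic), via dichloroketene 5 (not isolated)
Conditions: 4 (slow addition), Zn–Cu couple, DME, Et2O, ultrasound, 15–20 °C
Reagents that add atoms: none
Why: Zinc removes two chlorines from 4 to release dichloroketene 5, whose electrophilic central carbon is attacked by the alkene of 3 in an orthogonal approach, and both σ-bonds then form in one concerted but asynchronous thermal ketene–alkene [2+2] cycloaddition, the lagging bond closing at a carbon whose partial positive charge is stabilised by its alkynyl substituent. The closest known reaction type is the stereospecific addition of zinc-generated dichloroketene to cis-1,2-disubstituted and conjugated alkenes. The cyclobutane, the only ring closed in the route, is formed intermolecularly by simultaneous construction of C1–C4 and C2–C3 (target numbering), the ketene delivering the carbonyl and CCl2 carbons that later become the C3 and C4 methylenes. The two new stereocentres C1 and C2 are fixed by the Z geometry of 3, because the addition is suprafacial on the alkene and the two alkynyl groups must therefore end up cis; the adduct is racemic, which is of no consequence for a meso target. The step needs chemoselectivity for the alkene over the two triple bonds, which the triisopropylsilyl caps should provide by shielding the alkyne carbon at which a ketene would have to bond, helped by the propargylic charge stabilisation that only attack at the alkene enjoys; regiochemistry is moot because the two alkene carbons are equivalent. That preference is an extrapolation from simpler alkenes and is the main uncertainty of the route.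

Step 3
Reactants: 6 cis-2,2-dichloro-3,4-bis[(triisopropylsilyl)ethynyl]cyclobutan-1-one
Product: 7 cis-2,3-bis[(triisopropylsilyl)ethynyl]cyclobutan-1-one (racemic)
Conditions: Zn dust, NH4Cl, MeOH, 0 °C to rt; crude ketone used at once
Reagents that add atoms: none
Why: Zinc-mediated reductive dechlorination of an α,α-dichlorocyclobutanone, the usual sequel to a dichloroketene cycloaddition, runs through zinc enolates formed only on the chlorinated side, and the nearly neutral NH4Cl/MeOH medium should spare the epimerisable C2–H next to the carbonyl as well as the silylalkynes.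

Step 4
Reactants: 7 cis-2,3-bis[(triisopropylsilyl)ethynyl]cyclobutan-1-one
Product: 8 all-cis-2,3-bis[(triisopropylsilyl)ethynyl]cyclobutan-1-ol (racemic; expected major epimer)
Conditions: NaBH4, CeCl3·7H2O, MeOH, −78 °C
Reagents that add atoms: none
Why: A Luche-type borohydride reduction of the strained, highly electrophilic cyclobutanone is fast at −78 °C and only weakly basic, so the carbonyl is removed before the α-alkynyl stereocentre can epimerise; hydride should enter anti to the neighbouring alkynyl group to give mainly the all-cis alcohol, a configuration that is erased two steps later.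

Step 5
Reactants: 8 all-cis-2,3-bis[(triisopropylsilyl)ethynyl]cyclobutan-1-ol
Product: 10 O-[2,3-bis[(triisopropylsilyl)ethynyl]cyclobutyl] S-methyl dithiocarbonate (all-cis; racemic), via sodium xanthate salt 9 (not isolated)
Conditions: NaH, imidazole (cat.), THF, 0 °C; CS2; then MeI, 0 °C to rt
Reagents that add atoms: carbon disulfide, S=C=S; iodomethane, CI
Why: Xanthate formation, the first half of a Barton–McCombie deoxygenation: the sodium alkoxide adds to CS2 and the dithiocarbonate salt 9 is S-methylated, conditions that touch neither the silylalkynes nor the ring stereocentres.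

Step 6
Reactants: 10 O-[2,3-bis[(triisopropylsilyl)ethynyl]cyclobutyl] S-methyl dithiocarbonate
Product: 11 cis-1,2-bis[(triisopropylsilyl)ethynyl]cyclobutane (meso)
Conditions: Bu3SnH, AIBN (cat.), toluene, 80 °C
Reagents that add atoms: none
Why: Barton–McCombie radical deoxygenation: the stannyl radical adds to the thiocarbonyl sulfur, the adduct fragments to a secondary cyclobutyl radical, and hydrogen transfer from Bu3SnH (kept concentrated so that it outruns ring opening) leaves a methylene without touching C1 or C2, giving the meso cyclobutane.

Step 7
Reactants: 11 cis-1,2-bis[(triisopropylsilyl)ethynyl]cyclobutane; 12 5-bromo-2,2'-bithiophene (2 equiv, one per alkyne terminus)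
Product: 14 isocardopatine, via cis-1,2-diethynylcyclobutane 13 (not isolated)
Conditions: TBAF (2.2 equiv), THF, 0 °C to rt; then 12 (2.3 equiv), Pd(PPh3)4 (cat.), CuI (cat.), Et3N, degassed, 50 °C
Reagents that add atoms: second equivalent of 5-bromo-2,2'-bithiophene 12, Brc1ccc(-c2cccs2)s1
Why: Fluoride cleavage of both C(sp)–Si bonds followed in the same flask by a twofold Sonogashira coupling, in which one molecule of the α-bromothiophene 12 is consumed at each terminal alkyne, forms both alkyne–thienyl bonds while the volatile diyne 13 is never isolated, and neither operation affects the two cis ring stereocentres.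

Compound list
1 | (Z)-1,2-dichloroethylene | Cl/C=C\Cl | starting material
2 | ethynyltriisopropylsilane | C#C[Si](C(C)C)(C(C)C)C(C)C | starting material
3 | (Z)-1,6-bis(triisopropylsilyl)hex-3-ene-1,5-diyne | CC(C)[Si](C(C)C)(C(C)C)C#C/C=C\C#C[Si](C(C)C)(C(C)C)C(C)C | intermediate
4 | trichloroacetyl chloride | ClC(Cl)(Cl)C(Cl)=O | starting material
5 | dichloroketene | ClC(Cl)=C=O | intermediate (not isolated)
6 | cis-2,2-dichloro-3,4-bis[(triisopropylsilyl)ethynyl]cyclobutan-1-one, racemic | O=C1C(Cl)(Cl)[C@H](C#C[Si](C(C)C)(C(C)C)C(C)C)[C@@H]1C#C[Si](C(C)C)(C(C)C)C(C)C | intermediate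
7 | cis-2,3-bis[(triisopropylsilyl)ethynyl]cyclobutan-1-one, racemic | O=C1C[C@H](C#C[Si](C(C)C)(C(C)C)C(C)C)[C@@H]1C#C[Si](C(C)C)(C(C)C)C(C)C | intermediate
8 | all-cis-2,3-bis[(triisopropylsilyl)ethynyl]cyclobutan-1-ol, racemic (hydroxyl cis to both alkynyl groups; expected major epimer) | O[C@@H]1C[C@H](C#C[Si](C(C)C)(C(C)C)C(C)C)[C@@H]1C#C[Si](C(C)C)(C(C)C)C(C)C | intermediate
9 | sodium O-[all-cis-2,3-bis[(triisopropylsilyl)ethynyl]cyclobutyl] dithiocarbonate | [Na+].[S-]C(=S)O[C@@H]1C[C@H](C#C[Si](C(C)C)(C(C)C)C(C)C)[C@@H]1C#C[Si](C(C)C)(C(C)C)C(C)C | intermediate (not isolated)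
10 | O-[all-cis-2,3-bis[(triisopropylsilyl)ethynyl]cyclobutyl] S-methyl dithiocarbonate, racemic | CSC(=S)O[C@@H]1C[C@H](C#C[Si](C(C)C)(C(C)C)C(C)C)[C@@H]1C#C[Si](C(C)C)(C(C)C)C(C)C | intermediate
11 | cis-1,2-bis[(triisopropylsilyl)ethynyl]cyclobutane, meso | CC(C)[Si](C(C)C)(C(C)C)C#C[C@@H]1CC[C@@H]1C#C[Si](C(C)C)(C(C)C)C(C)C | intermediate
12 | 5-bromo-2,2'-bithiophene | Brc1ccc(-c2cccs2)s1 | starting material
13 | cis-1,2-diethynylcyclobutane, meso | C#C[C@@H]1CC[C@@H]1C#C | intermediate (not isolated)
14 | isocardopatine, cis-1,2-bis[(2,2'-bithiophen-5-yl)ethynyl]cyclobutane, meso | C(#C[C@@H]1CC[C@@H]1C#Cc1ccc(-c2cccs2)s1)c1ccc(-c2cccs2)s1 | target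

Total step count: 7. Longest linear sequence: 7 steps (1 to 14).

Steps most likely to fail

Step 2. The alkene, flanked by two sp-carbon substituents, may add too slowly, so that the ketene is lost to self-condensation, or cycloaddition may stray to a triple bond. The fallback sets out from 3 and comes back at 7, which makes step 3 unnecessary. N,N-Dimethylacetamide is activated with Tf2O and 2,4,6-collidine in 1,2-dichloroethane to give N,N-dimethylketeniminium triflate F1, a stronger electrophile that cannot dimerise. F1 should add to the alkene of 3 at reflux in a keteniminium–alkene [2+2] cycloaddition with retention of alkene geometry. The resulting cis-cyclobutaniminium triflate F2 is hydrolysed with aqueous NaHCO3 to the chlorine-free ketone 7.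

Step 3. While the ketone is present, enolisation toward the alkynyl-bearing carbon could epimerise that centre from cis to the more stable trans arrangement. The fallback sets out from 6 and comes back at 8, replacing steps 3 and 4 by reversing their order. The activated dichloroketone 6 is reduced first with NaBH4/CeCl3·7H2O in MeOH at −78 °C to the all-cis dichlorocyclobutanol F3, which has no enolisable carbonyl. Both chlorines are then removed by radical chain reduction with Bu3SnH/AIBN in toluene at 80 °C to give 8. Base is avoided throughout, because it would trigger ring contraction of the chlorohydrin.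

Step 6. Ring opening of the cyclobutyl radical by β-scission toward a propargylic radical, or stannyl radical addition to a triple bond, could compete with hydrogen transfer. The fallback sets out from 7 and comes back at 11, replacing steps 4 to 6 with a deoxygenation that uses no tin radicals. Ketone 7 is condensed with p-toluenesulfonyl hydrazide in MeOH at room temperature to the tosylhydrazone F4. F4 is reduced with catecholborane in CHCl3 at 0 °C and then warmed with NaOAc·3H2O, so that the derived alkyl diazene expels sulfinate and N2 and leaves the methylene of 11.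

Further compounds
F1 | step 2 | N,N-dimethylketeniminium triflate | C=C=[N+](C)C.[O-]S(=O)(=O)C(F)(F)F
F2 | step 2 | N-[cis-2,3-bis[(triisopropylsilyl)ethynyl]cyclobutylidene]-N-methylmethanaminium triflate, racemic | C[N+](C)=C1C[C@H](C#C[Si](C(C)C)(C(C)C)C(C)C)[C@@H]1C#C[Si](C(C)C)(C(C)C)C(C)C.[O-]S(=O)(=O)C(F)(F)F
F3 | step 3 | all-cis-2,2-dichloro-3,4-bis[(triisopropylsilyl)ethynyl]cyclobutan-1-ol, racemic | O[C@@H]1C(Cl)(Cl)[C@H](C#C[Si](C(C)C)(C(C)C)C(C)C)[C@@H]1C#C[Si](C(C)C)(C(C)C)C(C)C
F4 | step 6 | cis-2,3-bis[(triisopropylsilyl)ethynyl]cyclobutan-1-one p-toluenesulfonylhydrazone, racemic | Cc1ccc(cc1)S(=O)(=O)NN=C1C[C@H](C#C[Si](C(C)C)(C(C)C)C(C)C)[C@@H]1C#C[Si](C(C)C)(C(C)C)C(C)C
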